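Ring B is traced to cyclopent-2-en-1-one. Its carbinol carbon C(CH3)(OH) is a masked ketone; the next ring carbon carries the CH2 linker to ring A and the one after it the isopropenyl group, trans to each other. One flask adds isopropenyl to the enone β-carbon under chiral copper catalysis and traps the regiodefined enolate with methyl acrylate, forming both substituent bonds and both stereocentres from three commercial compounds. The acrylate ester carbon and its α-carbon then become two carbons of ring A through methyl addition with lactonisation, Claisen and Dieckmann condensations with diprenylated methyl acetoacetate, and a final C-acylation.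

Key step: step 1

Assumption: ring A is the six-membered acyl-trione ring and ring B the cyclopentane; 13 and the target are each one compound drawn as one enol tautomer; the route is written for the hand of the ferrocenyl diphosphine that gives the (S) β-centre, both hands being equally available.

Step 1
Reactants: 1 cyclopent-2-en-1-one; 2 isopropenylmagnesium bromide; 3 methyl acrylate
Product: 5 methyl 3-[(1R,5S)-2-oxo-5-(prop-1-en-2-yl)cyclopentyl]propanoate, via magnesium enolate 4 (not isolated)
Conditions: CuBr·S(CH3)2 (5 mol %), 1-[2-(diphenylphosphino)ferrocenyl]ethyldicyclohexylphosphine (6 mol %, Josiphos enantiomer giving the S enolate 4), t-BuOMe, −78 °C, slow addition of 2 (in Et2O or 2-methyltetrahydrofuran); then 3 (1.05 equiv), THF, −78 to −40 °C; aq. NH4Cl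
Reagents that add atoms: none
Why: The diphosphine–CuBr complex (monovalent copper) is transmetalated by 2, binds the enone as a π-complex and, through a trivalent-copper σ-alkenyl species, transfers isopropenyl to C3, leaving magnesium enolate 4 with its double bond fixed between C1 and C2; 4 then adds in Michael fashion to 3 and the adduct is protonated on quench. The closest known reaction type is the tandem copper-catalysed asymmetric conjugate addition of Grignard reagents to cyclic enones with in situ enolate trapping (three-component coupling of the prostanoid kind), here with a Michael acceptor as the trap. No ring is closed. The isopropenyl-bearing centre (S) is set by the chiral ligand, which should direct attack to the Si face of C3; the chain-bearing centre (R) is set by the substrate, acrylate approaching anti to the new isopropenyl group, and any cis isomer should epimerise to the trans ketone through the enol. The step needs 1,4- over 1,2-addition (secured by the copper catalyst at low temperature), bond formation at C2 and not C5 (secured because the enolate is generated regiospecifically and trapped before it equilibrates) and a single Michael addition (secured by about one equivalent of 3 added slowly at −78 °C and a cold quench).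

Step 2
Reactants: 5 methyl 3-[(1R,5S)-2-oxo-5-(prop-1-en-2-yl)cyclopentyl]propanoate
Product: 7 (4aR,5S,7aS)-7a-methyl-5-(prop-1-en-2-yl)hexahydrocyclopenta[b]pyran-2(3H)-one, via hydroxy ester 6 (not isolated)
Conditions: CeCl3 (dried), CH3MgBr, THF, −78 °C to rt; then PPTS (cat.), toluene, 40 °C
Reagents that add atoms: methylmagnesium bromide, C[Mg]Br
Why: The weakly basic, carbonyl-selective organocerium reagent should add to the ketone without enolisation or ester attack (1,2-addition) from the face trans to the adjacent chain, so the new tertiary alkoxide lies cis to the chain (S carbinol centre) and closes the cis-fused δ-lactone by intramolecular transesterification (lactonisation), which also separates it from any trans-alcohol.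

Step 3
Reactants: 8 methyl acetoacetate; 9 prenyl bromide
Product: 10 methyl 2,2-bis(3-methylbut-2-en-1-yl)-3-oxobutanoate
Conditions: 9 (2.3 equiv), K2CO3, acetone, reflux
Reagents that add atoms: none
Why: Double C-alkylation of a β-keto ester (acetoacetic ester alkylation) with a reactive allylic bromide should proceed at the doubly activated carbon until no acidic C–H remains there; no stereocentre is formed.

Step 4
Reactants: 7 (4aR,5S,7aS)-7a-methyl-5-(prop-1-en-2-yl)hexahydrocyclopenta[b]pyran-2(3H)-one; 10 methyl 2,2-bis(3-methylbut-2-en-1-yl)-3-oxobutanoate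
Product: 12 methyl 7-[(1R,2S,5S)-2-hydroxy-2-methyl-5-(prop-1-en-2-yl)cyclopentyl]-2,2-bis(3-methylbut-2-en-1-yl)-3,5-dioxoheptanoate, via lithium enolate 11 (not isolated)
Conditions: LiN(i-Pr)2 (2.2 equiv), 10 (2.3 equiv), THF, −78 °C; then 7, −78 to 0 °C; aq. NH4Cl
Reagents that add atoms: none
Why: In this crossed Claisen condensation 10 can enolise only at its methyl ketone, so a single enolate 11 forms; being less basic than a lactone enolate it should acylate at the lactone carbonyl instead of deprotonating it, ring opening frees the tertiary alkoxide and the β-diketone is held as its lithium enolate (hence the second equivalent of 11), and no stereocentre is touched.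

Step 5
Reactants: 12 methyl 7-[(1R,2S,5S)-2-hydroxy-2-methyl-5-(prop-1-en-2-yl)cyclopentyl]-2,2-bis(3-methylbut-2-en-1-yl)-3,5-dioxoheptanoate
Product: 13 3,5-dihydroxy-2-{[(1R,2S,5S)-2-hydroxy-2-methyl-5-(prop-1-en-2-yl)cyclopentyl]methyl}-4,4-bis(3-methylbut-2-en-1-yl)cyclohexa-2,5-dien-1-one (dienol form of the cyclohexane-1,3,5-trione)
Conditions: LiN(i-Pr)2 (3.5 equiv), THF, −78 °C to rt; 1 M HCl to pH 4, 0 °C
Reagents that add atoms: none
Why: In this Dieckmann condensation through the β-diketone γ-carbanion, base removes the hydroxyl proton, a proton of the central CH2 and then the only available γ-proton (C6, next to the linker CH2), and this carbon should attack the methyl ester in a 6-exo-trig acyl substitution to give the trione as its stabilised enolate, the ring B stereocentres being remote from every acidic site.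

Step 6
Reactants: 13 3,5-dihydroxy-2-{[(1R,2S,5S)-2-hydroxy-2-methyl-5-(prop-1-en-2-yl)cyclopentyl]methyl}-4,4-bis(3-methylbut-2-en-1-yl)cyclohexa-2,5-dien-1-one
Product: 15 3,5-dihydroxy-4-{[(1R,2S,5S)-2-hydroxy-2-methyl-5-(prop-1-en-2-yl)cyclopentyl]methyl}-6,6-bis(3-methylbut-2-en-1-yl)-2-(3-methylbutanoyl)cyclohexa-2,4-dien-1-one (CNP0332156.1), via enol ester 14 (not isolated)
Conditions: 3-methylbutanoic acid, DCC, DMAP, CH2Cl2, 0 °C to rt
Reagents that add atoms: 3-methylbutanoic acid (isovaleric acid), CC(C)CC(=O)O
Why: In this carbodiimide/DMAP C-acylation of a cyclic β-dicarbonyl the enol is first O-acylated to 14 and DMAP should then shuttle the acyl group to the unsubstituted ring carbon between two carbonyls (O-to-C acyl migration), where the product is held as a hydrogen-bonded enolised β-triketone, while the hindered tertiary alcohol should stay free and no stereocentre is affected.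

Compound list
1 | cyclopent-2-en-1-one | O=C1C=CCC1 | starting material
2 | isopropenylmagnesium bromide | C=C(C)[Mg]Br | starting material
3 | methyl acrylate | C=CC(=O)OC | starting material
4 | bromomagnesium (3S)-3-(prop-1-en-2-yl)cyclopent-1-en-1-olate | C=C(C)[C@H]1CCC(O[Mg]Br)=C1 | intermediate (not isolated)
5 | methyl 3-[(1R,5S)-2-oxo-5-(prop-1-en-2-yl)cyclopentyl]propanoate | C=C(C)[C@H]1CCC(=O)[C@@H]1CCC(=O)OC | intermediate
6 | methyl 3-[(1R,2S,5S)-2-hydroxy-2-methyl-5-(prop-1-en-2-yl)cyclopentyl]propanoate (present as its metal alkoxide) | C=C(C)[C@H]1CC[C@](C)(O)[C@@H]1CCC(=O)OC | intermediate (not isolated)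
7 | (4aR,5S,7aS)-7a-methyl-5-(prop-1-en-2-yl)hexahydrocyclopenta[b]pyran-2(3H)-one | C=C(C)[C@H]1CC[C@](C)(O2)[C@@H]1CCC2=O | intermediate
8 | methyl acetoacetate | CC(=O)CC(=O)OC | starting material
9 | prenyl bromide (1-bromo-3-methylbut-2-ene) | CC(C)=CCBr | starting material
10 | methyl 2,2-bis(3-methylbut-2-en-1-yl)-3-oxobutanoate | CC(=O)C(CC=C(C)C)(CC=C(C)C)C(=O)OC | intermediate
11 | lithium enolate of 10 (methyl 3-lithiooxy-2,2-bis(3-methylbut-2-en-1-yl)but-3-enoate) | C=C(O[Li])C(CC=C(C)C)(CC=C(C)C)C(=O)OC | intermediate (not isolated)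
12 | methyl 7-[(1R,2S,5S)-2-hydroxy-2-methyl-5-(prop-1-en-2-yl)cyclopentyl]-2,2-bis(3-methylbut-2-en-1-yl)-3,5-dioxoheptanoate | C=C(C)[C@H]1CC[C@](C)(O)[C@@H]1CCC(=O)CC(=O)C(CC=C(C)C)(CC=C(C)C)C(=O)OC | intermediate
13 | 3,5-dihydroxy-2-{[(1R,2S,5S)-2-hydroxy-2-methyl-5-(prop-1-en-2-yl)cyclopentyl]methyl}-4,4-bis(3-methylbut-2-en-1-yl)cyclohexa-2,5-dien-1-one | C=C(C)[C@H]1CC[C@](C)(O)[C@@H]1CC1=C(O)C(CC=C(C)C)(CC=C(C)C)C(O)=CC1=O | intermediate
14 | 5-hydroxy-2-{[(1R,2S,5S)-2-hydroxy-2-methyl-5-(prop-1-en-2-yl)cyclopentyl]methyl}-4,4-bis(3-methylbut-2-en-1-yl)-3-oxocyclohexa-1,5-dien-1-yl 3-methylbutanoate (drawn as one O-acyl regioisomer) | C=C(C)[C@H]1CC[C@](C)(O)[C@@H]1CC1=C(OC(=O)CC(C)C)C=C(O)C(CC=C(C)C)(CC=C(C)C)C1=O | intermediate (not isolated)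
15 | 3,5-dihydroxy-4-{[(1R,2S,5S)-2-hydroxy-2-methyl-5-(prop-1-en-2-yl)cyclopentyl]methyl}-6,6-bis(3-methylbut-2-en-1-yl)-2-(3-methylbutanoyl)cyclohexa-2,4-dien-1-one | C=C(C)[C@H]1CC[C@](C)(O)[C@@H]1CC1=C(O)C(CC=C(C)C)(CC=C(C)C)C(=O)C(C(=O)CC(C)C)=C1O | target

Total step count: 6. Longest linear sequence: 5 steps (1, 2, 4, 5, 6); step 3 is a one-step side branch.

Steps most likely to fail

Step 1. After the first Michael addition the ester enolate can hand its charge to the ring and a second acrylate can add, or acrylate can oligomerise anionically, so the one-flask trapping may not stop at the 1:1 adduct. The fallback sets out from enolate 4 (made from 1 and 2 as before) and returns at 5. Enolate 4 is silylated with (CH3)3SiCl/Et3N and isolated as trimethyl{[(3S)-3-(prop-1-en-2-yl)cyclopent-1-en-1-yl]oxy}silane F1. CH3Li in THF regenerates the regiodefined lithium enolate, which is added at −78 °C to methyl 2-(trimethylsilyl)acrylate (C=C([Si](C)(C)C)C(=O)OC), an acceptor whose α-silyl ester enolate is too stabilised and hindered to add again. This should give methyl 3-[(1R,5S)-2-oxo-5-(prop-1-en-2-yl)cyclopentyl]-2-(trimethylsilyl)propanoate F2. KF in CH3OH then removes the silyl group and lets the ring centre settle trans, giving 5.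

Step 2. Facial selectivity of the methyl addition may be insufficient, because attack anti to the chain is attack syn to the β-isopropenyl group; the trans-hydroxy ester that results cannot lactonise. The fallback sets out from 5 and returns at 7, and delivers the oxygen from the chain itself. Wittig methylenation (Ph3PCH3Br, KOC(CH3)3, THF) should give methyl 3-[(1R,5S)-2-methylidene-5-(prop-1-en-2-yl)cyclopentyl]propanoate F3. LiOH in THF/H2O gives 3-[(1R,5S)-2-methylidene-5-(prop-1-en-2-yl)cyclopentyl]propanoic acid F4. Iodolactonisation (I2, NaHCO3, CH3CN, 0 °C) closes the ring 6-exo onto the exocyclic alkene, necessarily cis to the chain and faster than seven-membered closure onto the isopropenyl group, giving (4aR,5S,7aS)-7a-(iodomethyl)-5-(prop-1-en-2-yl)hexahydrocyclopenta[b]pyran-2(3H)-one F5. Radical deiodination with Bu3SnH/AIBN, run at high tin hydride concentration so that hydrogen transfer outruns cyclisation onto the isopropenyl group, should give 7.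

Step 4. Acylation of the hindered ketone enolate 11 by the lactone may be slow, leaving time for proton exchange and self-condensation of the enolate. The fallback sets out from 7 and returns at 12, with the roles of the partners reversed. CH3Li (1 equiv, THF, −78 °C) opens 7 through its stable tetrahedral adduct to 4-[(1R,2S,5S)-2-hydroxy-2-methyl-5-(prop-1-en-2-yl)cyclopentyl]butan-2-one F6 (in equilibrium with its cyclic hemiketal). Separately, dimethyl malonate and 9 (K2CO3, acetone, reflux) give dimethyl 2,2-bis(3-methylbut-2-en-1-yl)propanedioate F7, a non-enolisable acyl donor that tolerates excess base. F6 is treated with LiN(i-Pr)2 (3 equiv, THF, −78 °C) to form the alkoxide and the kinetic methyl enolate, which is acylated by F7 to give 12 after aq. NH4Cl.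

Further compounds
F1 | step 1 | trimethyl{[(3S)-3-(prop-1-en-2-yl)cyclopent-1-en-1-yl]oxy}silane | C=C(C)[C@H]1CCC(O[Si](C)(C)C)=C1
F2 | step 1 | methyl 3-[(1R,5S)-2-oxo-5-(prop-1-en-2-yl)cyclopentyl]-2-(trimethylsilyl)propanoate (mixture at the silyl-bearing carbon) | C=C(C)[C@H]1CCC(=O)[C@@H]1CC([Si](C)(C)C)C(=O)OC
F3 | step 2 | methyl 3-[(1R,5S)-2-methylidene-5-(prop-1-en-2-yl)cyclopentyl]propanoate | C=C(C)[C@H]1CCC(=C)[C@@H]1CCC(=O)OC
F4 | step 2 | 3-[(1R,5S)-2-methylidene-5-(prop-1-en-2-yl)cyclopentyl]propanoic acid | C=C(C)[C@H]1CCC(=C)[C@@H]1CCC(=O)O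
F5 | step 2 | (4aR,5S,7aS)-7a-(iodomethyl)-5-(prop-1-en-2-yl)hexahydrocyclopenta[b]pyran-2(3H)-one | C=C(C)[C@H]1CC[C@](CI)(O2)[C@@H]1CCC2=O
F6 | step 4 | 4-[(1R,2S,5S)-2-hydroxy-2-methyl-5-(prop-1-en-2-yl)cyclopentyl]butan-2-one | C=C(C)[C@H]1CC[C@](C)(O)[C@@H]1CCC(C)=O
F7 | step 4 | dimethyl 2,2-bis(3-methylbut-2-en-1-yl)propanedioate | COC(=O)C(CC=C(C)C)(CC=C(C)C)C(=O)OC
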